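## The problem

The target (21) is a linear tetramer of polyhydroxybenzenes joined only by three diaryl ether oxygens and carrying eleven free phenols: ring A (2,4,6-trihydroxyphenyl), ring B (a 3,4-dihydroxyphenylene with its ether oxygens at C1 and C5), ring C, and ring D (3,4,5-trihydroxyphenyl). It has no stereocenter, so nothing has to be controlled in space. The whole task is to put oxygen on the right carbons and to decide which oxygens become ethers.

Ring C is numbered here C1 (O to ring B), C2 (OH), C3 (H), C4 (OH), C5 (O to ring D), C6 (OH). It is the hard part: five contiguous oxygenated carbons, two of them ether carbons flanked on both sides by oxygen, cannot be reached by stepwise substitution of a simple benzene. All three ether links are electron-rich on both sides and hindered, so each C–O coupling is demanding and the order of couplings matters. The free polyphenol, with its pyrogallol and hydroxyquinol arrays, is oxidised by air as soon as base is present, so all hydroxyls must travel as ethers and be released together at the very end.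

The feature that makes the key step possible is a mapping of ring C onto two small pieces. C4, C5, C6 and C1 with their four oxygens correspond to the four carbons of squaric acid (1). C2 with its oxygen and the lone C3–H correspond to an α-alkoxyvinyl group. A squarate-derived 4-(1-alkoxyvinyl)cyclobutenone therefore already holds all six carbons and all five oxygens of ring C, with ring D on the C5 oxygen, and a thermal ring expansion only has to make the C3–C4 bond.

## Retrosynthesis

**21 from 20.** The eleven O–CH3 bonds of the undecamethyl ether 20 are cut. Methyl is chosen for every hydroxyl because the ring C oxygens arrive as methyl ethers at no cost (from the squarate ester and the vinyl ether). One ether type also lets a single boron Lewis acid finish the synthesis. Precursor 20 is air-stable and chromatographable, which the target is not. The forward step must cleave eleven alkyl–oxygen bonds and leave the three aryl–O–aryl links alone.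

**20 from 14 and 19.** The bond between the ring C oxygen and C5 of ring B is cut. The oxygen has to stay on ring C because it is the former carbinol oxygen of the cyclobutenone. The cut divides the molecule into halves of similar size, the ring C–D phenol 14 and the ring A–B bromide 19. The mirror arrangement (A–B phenol on the squarate, ring D attached last through an unhindered aryl halide) would make the last coupling easier. It would, however, drag the larger fragment through seven linear steps. The forward reaction is the hardest conventional step: a copper-catalysed Ullmann coupling of a doubly ortho-substituted phenol with an ortho-methoxy aryl bromide.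

**19 from 17 and 18, and 17 from 15.** The ring A oxygen–ring B bond is cut. The hindered phenol 18 meets the dihalide 17, which carries iodine at the open position and bromine next to a methoxy group. The order of the two ether formations on ring B is thereby programmed by halogen reactivity and by sterics. Dihalide 17 goes back through phenol 16 to commercial 15 by para-iodination and O-methylation.

**14 from 12 through 13.** No skeletal bond is cut; two protecting-group operations are removed. The ring expansion delivers the oxygen destined to stay a hydroxyl (on C4) as the free phenol, and the oxygen destined for ring B (on C1) as an acetal. The free phenol is capped as its methyl ether (13) and the acetal is then removed (14). These two steps are the price of having the two hydroquinone oxygens differentiated automatically.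

**12 from 9 (key disconnection).** The C3–C4 bond of ring C is cut and the ring is contracted to the cyclobutenone 9, retracing the dienone 11 and the dienylketene 10. This replaces a pentaoxygenated benzene by a four-membered ring in which every oxygen is already attached. Against a stepwise oxygenation of a benzene, it needs no directing or blocking groups. The forward reaction needs the carbinol oxygen to rotate outward on ring opening, so that the methoxyvinyl group faces the ketene.

**9 from 8, and 8 from 5 and 6.** The acetal is removed (8) and the bond between the carbinol carbon and the vinyl carbon is cut. This leads to the mixed squarate 5 and the lithiated vinyl ether 7, made from methyl vinyl ether 6. The forward addition must choose the carbonyl next to the methoxy-bearing carbon.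

**5 from 2 and 3, and 2 from 1.** The two ester C–O bonds of the squarate are cut. The dichloride 2 takes the methoxy group first (chloro ester 4) and then the ring D phenol 3. Dichloride 2 comes from squaric acid 1. Ring D and its ether link thus cost no coupling step at all.

## Roads not taken

**Alternative 1:** Both C–O bonds from ring C to its ether oxygens are cut at once. The linchpin A1 is a symmetric difluoro dialdehyde in which each fluorine is ortho to one formyl group and para to the other. It would be substituted in one pot, first by the phenoxide of the A–B phenol A2 and then by the phenoxide of 3, to give the tetraaryl dialdehyde A3. A twofold Baeyer–Villiger oxidation would then turn the formyl groups into the C2 and C4 hydroxyls before global demethylation.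
- Merits: it is the most convergent plan. Both hindered ring C ethers are made by nucleophilic aromatic substitution instead of copper coupling, which is exactly where the chosen route is weakest. After fragment preparation it is shorter.
- Weak points: the second fluorine stays fully activated after the first substitution, because the new aryloxy group is meta to it. Clean mono-substitution with two valuable phenoxides is therefore a matter of stoichiometry, not of structure. A1 is not a catalogue compound. A2 costs as much as bromide 19 plus a hydroxylation. A double peracid oxidation has to be run on a very electron-rich tetraaryl ether.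
- Comparison: the chosen plan offers commercial starting materials, no statistical step, an oxygen pattern fixed by connectivity and no peracid on the assembled polyether. It concedes step count and the ease of the hindered ether bonds.

**Alternative 2:** One C–C bond in ring A and one in ring C are cut, each between the ether-bearing carbon and a neighbouring C–OH carbon. Ring B would carry two poly-β-carbonyl ester arms (A4). Excess base would make the aryloxymethyl carbons attack the ester carbons in a double Claisen closure, giving A5, in which rings A and C emerge as free phenols.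
- Merits: it is biomimetic and forms two rings in one operation. Only five methyl ethers remain to be cleaved. The ring B ethers are made by simple alkylation, not by hindered arylation.
- Weak points: chains of this kind prefer lactonisation to 4-hydroxypyranones or aldol closure over C-acylation. The carbon that must attack is the least acidic one in a polyanion. A4 is long to make and hard to handle. Two closures in one molecule multiply the risk.
- Comparison: it is clearly better in the final deprotection and in avoiding hindered couplings. The chosen plan sets against this a ring-forming step whose outcome does not depend on which of several cyclisation modes wins, and stable precursors of a known compound class.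

**Alternative 3:** Three C–C bonds of ring B are cut. A 3-aryloxy-4-methoxycyclobutenone carrying rings C–D (A6) would be heated with the ethynyl ether of ring A (A7). Vinylketene formation, (2+2) addition, ring opening and six-electron closure (Danheiser benzannulation) would give A8 with one free ring B hydroxyl.
- Merits: both ethers of ring B exist before ring B does. The hindered link between rings B and C is forged by vinylogous substitution on a cyclobutenone, which is easier than the copper coupling of step 11.
- Weak points: it does nothing for ring C. The C–D phenol 14 (or an equivalent) is still required to make A6, so ring C would have to be built by a separate sequence of its own. A6 belongs to a little-explored cyclobutenone type. A7, the ynol ether of a doubly ortho-substituted phenol, is labile and less reactive than alkyl or silyl ynol ethers.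
- Comparison: it is as good as or better than the chosen plan for the B–C ether. The chosen plan solves the ring C problem and the D–C ether in one construction and reaches the target in fewer operations.

Key step: step 5

Assumption: the target is achiral; 2-bromo-6-methoxyphenol and 2,4,6-trimethoxyphenol are taken as purchasable; the one stereocenter of intermediates 8 and 9 is carried racemic and vanishes in step 5.

## Route

Step 1
Reactants: 1 squaric acid
Product: 2 squaric acid dichloride (3,4-dichlorocyclobut-3-ene-1,2-dione)
Conditions: (COCl)2, DMF (cat.), CH2Cl2, rt to 40 °C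
Reagents that add atoms: oxalyl chloride, ClC(=O)C(Cl)=O
Why: Vilsmeier-type activation turns both vinylogous acid hydroxyls into vinylogous acid chlorides; this is the standard preparation of the dichloride.

Step 2
Reactants: 2 squaric acid dichloride; 3 3,4,5-trimethoxyphenol
Product: 5 3-methoxy-4-(3,4,5-trimethoxyphenoxy)cyclobut-3-ene-1,2-dione, via 3-chloro-4-methoxycyclobut-3-ene-1,2-dione 4 (not isolated)
Conditions: MeOH (1.0 equiv), CH2Cl2, 0 °C to rt; then 3, Et3N, CH2Cl2, −30 to 0 °C
Reagents that add atoms: methanol, CO
Why: Two addition–elimination reactions at vinylogous acid chloride carbons; the first methoxy group is a strong donor that slows a second methanolysis, so one equivalent stops at 4, and the phenoxide of 3 then displaces only the remaining chloride.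

Step 3
Reactants: 5 3-methoxy-4-(3,4,5-trimethoxyphenoxy)cyclobut-3-ene-1,2-dione; 6 methyl vinyl ether
Product: 8 4-hydroxy-3-methoxy-4-(1-methoxyethenyl)-2-(3,4,5-trimethoxyphenoxy)cyclobut-2-en-1-one (racemic), via 1-methoxyvinyllithium 7 (not isolated)
Conditions: 6, t-BuLi, THF, −78 to 0 °C; then added to 5, THF, −78 °C; sat. aq NH4Cl, −78 °C
Reagents that add atoms: none
Why: α-Lithiation of the vinyl ether gives an acyl-anion-type organolithium that adds 1,2 to a squarate carbonyl at low temperature; the carbonyl next to the methoxy carbon should be attacked because it is conjugated through the ring double bond with the weaker aryloxy donor and is the less shielded one; the carbinol stereocenter forms racemic and is erased in step 5.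

Step 4
Reactants: 8 4-hydroxy-3-methoxy-4-(1-methoxyethenyl)-2-(3,4,5-trimethoxyphenoxy)cyclobut-2-en-1-one
Product: 9 3-methoxy-4-(1-methoxyethenyl)-4-(methoxymethoxy)-2-(3,4,5-trimethoxyphenoxy)cyclobut-2-en-1-one (racemic)
Conditions: MOMCl, i-Pr2NEt, Bu4NI (cat.), CH2Cl2, 0 °C to rt
Reagents that add atoms: chloromethyl methyl ether, COCCl
Why: Williamson-type O-alkylation of the tertiary carbinol with a very reactive α-chloro ether under amine base; the basic medium spares the enol ether and the vinylogous ester.

Step 5
Reactants: 9 3-methoxy-4-(1-methoxyethenyl)-4-(methoxymethoxy)-2-(3,4,5-trimethoxyphenoxy)cyclobut-2-en-1-one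
Product: 12 3,5-dimethoxy-4-(methoxymethoxy)-2-(3,4,5-trimethoxyphenoxy)phenol, via dienylketene 10 (not isolated), via cyclohexa-2,4-dienone 11 (not isolated)
Conditions: toluene (0.02 M, degassed), 110 °C, argon
Reagents that add atoms: none
Why: Moore rearrangement: thermal conrotatory four-electron opening of the C1–C4 bond of the cyclobutenone gives the (Z)-dienylketene 10, in which the acetal oxygen has turned outward and the 1-methoxyvinyl group inward, next to the ketene. Ring C then closes by thermal disrotatory six-electron electrocyclisation, the ketene carbon bonding to the methylene terminus (the C3–C4 bond of ring C), to give dienone 11, which enolises to the phenol under the drive of aromatisation. The closest known reaction type is the thermal ring expansion of squarate-derived 4-alkenyl-4-alkoxy- or 4-siloxycyclobutenones to mono-protected hydroquinones. No stereocenter is created; the single one of 9 disappears on ring opening. The selectivity needed is torquoselectivity, and it is secured by the donor oxygen on the sp3 carbon, which prefers outward rotation over the vinyl group. Regiochemistry needs no control: four ring carbons with their oxygens come from the squarate, the fifth oxygenated carbon and the C–H from the vinyl ether, so the pattern follows from connectivity. The former carbonyl oxygen appears as the free phenol and the carbinol oxygen as the methoxymethyl ether, which differentiates the two hydroquinone oxygens.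

Step 6
Reactants: 12 3,5-dimethoxy-4-(methoxymethoxy)-2-(3,4,5-trimethoxyphenoxy)phenol
Product: 13 1,3,5-trimethoxy-2-(methoxymethoxy)-4-(3,4,5-trimethoxyphenoxy)benzene
Conditions: MeI, K2CO3, acetone, 56 °C
Reagents that add atoms: iodomethane, CI
Why: Williamson methylation of the unhindered phenol; the acetal and the aryl ethers are inert to carbonate.

Step 7
Reactants: 13 1,3,5-trimethoxy-2-(methoxymethoxy)-4-(3,4,5-trimethoxyphenoxy)benzene
Product: 14 2,4,6-trimethoxy-3-(3,4,5-trimethoxyphenoxy)phenol
Conditions: HCl (2 M in MeOH), THF, 40 °C, argon
Reagents that add atoms: none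
Why: Acid-catalysed acetal exchange with methanol removes the aryl methoxymethyl ether; methyl and diaryl ethers do not react with dilute acid.

Step 8
Reactants: 15 2-bromo-6-methoxyphenol
Product: 16 2-bromo-4-iodo-6-methoxyphenol
Conditions: NIS, p-TsOH (cat.), MeCN, 0 °C to rt
Reagents that add atoms: N-iodosuccinimide, O=C1CCC(=O)N1I
Why: Electrophilic aromatic iodination; the hydroxyl is the strongest director and both its ortho positions are occupied, so iodine enters para.

Step 9
Reactants: 16 2-bromo-4-iodo-6-methoxyphenol
Product: 17 1-bromo-5-iodo-2,3-dimethoxybenzene
Conditions: MeI, K2CO3, DMF, rt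
Reagents that add atoms: iodomethane, CI
Why: Williamson methylation of the phenol; no other nucleophilic site is present.

Step 10
Reactants: 17 1-bromo-5-iodo-2,3-dimethoxybenzene; 18 2,4,6-trimethoxyphenol
Product: 19 1-bromo-2,3-dimethoxy-5-(2,4,6-trimethoxyphenoxy)benzene
Conditions: CuI (10 mol %), picolinic acid (20 mol %), K3PO4, DMSO, 80 °C, argon
Reagents that add atoms: none
Why: Ligand-accelerated Ullmann diaryl ether synthesis, a system suited to 2,6-disubstituted phenols; the unhindered C–I bond reacts with copper much faster than the C–Br bond beside methoxy, so ring A is attached only at C5.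

Step 11
Reactants: 14 2,4,6-trimethoxy-3-(3,4,5-trimethoxyphenoxy)phenol; 19 1-bromo-2,3-dimethoxy-5-(2,4,6-trimethoxyphenoxy)benzene
Product: 20 1-[2,3-dimethoxy-5-(2,4,6-trimethoxyphenoxy)phenoxy]-2,4,6-trimethoxy-3-(3,4,5-trimethoxyphenoxy)benzene
Conditions: CuI (20 mol %), picolinic acid (40 mol %), K3PO4, DMSO, 110 °C, argon
Reagents that add atoms: none
Why: Ullmann coupling of the hindered phenoxide with the ortho-methoxy aryl bromide under the same copper–picolinate system at higher temperature; each partner has a single reactive site, so only the desired C–O bond can form.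

Step 12
Reactants: 20 1-[2,3-dimethoxy-5-(2,4,6-trimethoxyphenoxy)phenoxy]-2,4,6-trimethoxy-3-(3,4,5-trimethoxyphenoxy)benzene
Product: 21 3-[2,4,6-trihydroxy-3-(3,4,5-trihydroxyphenoxy)phenoxy]-5-(2,4,6-trihydroxyphenoxy)benzene-1,2-diol (target)
Conditions: BBr3 (excess), CH2Cl2, −78 °C to rt; H2O, 0 °C, argon
Reagents that add atoms: none
Why: Lewis-acid cleavage of aryl methyl ethers by BBr3 (oxonium formation, then bromide attack on methyl); the diaryl ether oxygens carry no sp3 carbon and survive; hydrolysis under argon should release the undecaphenol.

## Compound list

1 | squaric acid (3,4-dihydroxycyclobut-3-ene-1,2-dione) | OC1=C(O)C(=O)C1=O | starting material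
2 | squaric acid dichloride (3,4-dichlorocyclobut-3-ene-1,2-dione) | ClC1=C(Cl)C(=O)C1=O | intermediate
3 | 3,4,5-trimethoxyphenol | COc1cc(O)cc(OC)c1OC | starting material
4 | 3-chloro-4-methoxycyclobut-3-ene-1,2-dione | COC1=C(Cl)C(=O)C1=O | intermediate
5 | 3-methoxy-4-(3,4,5-trimethoxyphenoxy)cyclobut-3-ene-1,2-dione | COC1=C(Oc2cc(OC)c(OC)c(OC)c2)C(=O)C1=O | intermediate
6 | methyl vinyl ether | COC=C | starting material
7 | 1-methoxyvinyllithium | [Li]C(=C)OC | intermediate
8 | 4-hydroxy-3-methoxy-4-(1-methoxyethenyl)-2-(3,4,5-trimethoxyphenoxy)cyclobut-2-en-1-one (racemic) | O=C1C(Oc2cc(OC)c(OC)c(OC)c2)=C(OC)C1(O)C(OC)=C | intermediate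
9 | 3-methoxy-4-(1-methoxyethenyl)-4-(methoxymethoxy)-2-(3,4,5-trimethoxyphenoxy)cyclobut-2-en-1-one (racemic) | O=C1C(Oc2cc(OC)c(OC)c(OC)c2)=C(OC)C1(OCOC)C(OC)=C | intermediate
10 | (3Z)-3,5-dimethoxy-4-(methoxymethoxy)-2-(3,4,5-trimethoxyphenoxy)hexa-1,3,5-trien-1-one (dienylketene) | O=C=C(Oc1cc(OC)c(OC)c(OC)c1)/C(OC)=C(OCOC)\C(OC)=C | intermediate
11 | 3,5-dimethoxy-4-(methoxymethoxy)-2-(3,4,5-trimethoxyphenoxy)cyclohexa-2,4-dien-1-one | O=C1CC(OC)=C(OCOC)C(OC)=C1Oc1cc(OC)c(OC)c(OC)c1 | intermediate
12 | 3,5-dimethoxy-4-(methoxymethoxy)-2-(3,4,5-trimethoxyphenoxy)phenol | COCOc1c(OC)cc(O)c(Oc2cc(OC)c(OC)c(OC)c2)c1OC | intermediate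
13 | 1,3,5-trimethoxy-2-(methoxymethoxy)-4-(3,4,5-trimethoxyphenoxy)benzene | COCOc1c(OC)cc(OC)c(Oc2cc(OC)c(OC)c(OC)c2)c1OC | intermediate
14 | 2,4,6-trimethoxy-3-(3,4,5-trimethoxyphenoxy)phenol | Oc1c(OC)cc(OC)c(Oc2cc(OC)c(OC)c(OC)c2)c1OC | intermediate
15 | 2-bromo-6-methoxyphenol | COc1cccc(Br)c1O | starting material
16 | 2-bromo-4-iodo-6-methoxyphenol | COc1cc(I)cc(Br)c1O | intermediate
17 | 1-bromo-5-iodo-2,3-dimethoxybenzene | COc1cc(I)cc(Br)c1OC | intermediate
18 | 2,4,6-trimethoxyphenol | COc1cc(OC)c(O)c(OC)c1 | starting material
19 | 1-bromo-2,3-dimethoxy-5-(2,4,6-trimethoxyphenoxy)benzene | COc1cc(OC)c(Oc2cc(OC)c(OC)c(Br)c2)c(OC)c1 | intermediate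
20 | 1-[2,3-dimethoxy-5-(2,4,6-trimethoxyphenoxy)phenoxy]-2,4,6-trimethoxy-3-(3,4,5-trimethoxyphenoxy)benzene | COc1cc(OC)c(Oc2cc(OC)c(OC)c(Oc3c(OC)cc(OC)c(Oc4cc(OC)c(OC)c(OC)c4)c3OC)c2)c(OC)c1 | intermediate
21 | 3-[2,4,6-trihydroxy-3-(3,4,5-trihydroxyphenoxy)phenoxy]-5-(2,4,6-trihydroxyphenoxy)benzene-1,2-diol | Oc1cc(O)c(Oc2cc(O)c(O)c(Oc3c(O)cc(O)c(Oc4cc(O)c(O)c(O)c4)c3O)c2)c(O)c1 | target

## Step count and least certain steps

Total step count: 12. Longest linear sequence: 9 steps (steps 1 to 7, 11 and 12); steps 8 to 10 form the side branch to 19.

**Step 5 (key step).** The most likely failure is a loss of material along the ketene manifold: partial inward rotation of the acetal oxygen, capture of the ketene by the electron-rich ring D, or thermal breakdown of the enol ether before closure. Fallback: set out from carbinol 8 and heat it unprotected (toluene, 110 °C, argon). A free hydroxyl is the strongest outward-rotating group in this reaction class, so closure should give the hydroquinone 3,5-dimethoxy-2-(3,4,5-trimethoxyphenoxy)benzene-1,4-diol F1. Of its two hydroxyls, the one beside the ring C–H is unhindered and the other lies between two methoxy groups. One equivalent of MeI with K2CO3 in acetone under argon should therefore methylate the former and return the route at 14, bypassing 9, 12 and 13.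

**Step 3.** The donor difference between methoxy and aryloxy is real but moderate, so addition may be split between the two carbonyls. Some aryloxide may also be lost by conjugate addition–elimination. Fallback: remove the choice by symmetry.
- Dichloride 2 with two equivalents of 3 and Et3N gives 3,4-bis(3,4,5-trimethoxyphenoxy)cyclobut-3-ene-1,2-dione F2.
- Organolithium 7 adds to either of its equivalent carbonyls to give 4-hydroxy-4-(1-methoxyethenyl)-2,3-bis(3,4,5-trimethoxyphenoxy)cyclobut-2-en-1-one F3.
- F3 is capped with MOMCl and i-Pr2NEt to 4-(1-methoxyethenyl)-4-(methoxymethoxy)-2,3-bis(3,4,5-trimethoxyphenoxy)cyclobut-2-en-1-one F4.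
- Only the aryloxy group on the β-carbon of the enone is a vinylogous aryl ester. One equivalent of NaOMe in MeOH–THF at −40 to 0 °C should exchange it by addition–elimination, leave the α-aryloxy group untouched, release 3 for recovery and return the route at 9.

**Step 11.** Both partners are ortho-substituted and electron-rich, so the copper coupling may stall while 19 is slowly reduced and the phenoxide of 14 is oxidised. Fallback: change the bond-forming manifold. Bromide 19 is converted by bromine–lithium exchange (n-BuLi, THF, −78 °C), borylation with B(Oi-Pr)3 and acidic work-up into [2,3-dimethoxy-5-(2,4,6-trimethoxyphenoxy)phenyl]boronic acid F5. F5 is coupled with 14 under Chan–Lam–Evans conditions (Cu(OAc)2, pyridine, 4 Å sieves, CH2Cl2, dry air, rt). There the C–O bond forms by reductive elimination from trivalent copper at room temperature. The route is rejoined at 20.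

**Step 12.** Cleavage of eleven methyl ethers may stop at partly methylated boron chelates, and the free polyphenol may be oxidised during isolation. Fallback: do not isolate the phenol directly. The crude product from 20 and BBr3 is acetylated at once (Ac2O, pyridine, argon) to the undecaacetate of the target F6. This should be stable and chromatographable, so that incompletely demethylated material can be separated and resubmitted. Acidic methanolysis (HCl in degassed MeOH, rt, argon) then releases 21 without base or oxidant.

Further compounds
F1 | step 5 | 3,5-dimethoxy-2-(3,4,5-trimethoxyphenoxy)benzene-1,4-diol | Oc1c(OC)cc(O)c(Oc2cc(OC)c(OC)c(OC)c2)c1OC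
F2 | step 3 | 3,4-bis(3,4,5-trimethoxyphenoxy)cyclobut-3-ene-1,2-dione | O=C1C(=O)C(Oc2cc(OC)c(OC)c(OC)c2)=C1Oc1cc(OC)c(OC)c(OC)c1
F3 | step 3 | 4-hydroxy-4-(1-methoxyethenyl)-2,3-bis(3,4,5-trimethoxyphenoxy)cyclobut-2-en-1-one (racemic) | O=C1C(Oc2cc(OC)c(OC)c(OC)c2)=C(Oc2cc(OC)c(OC)c(OC)c2)C1(O)C(OC)=C
F4 | step 3 | 4-(1-methoxyethenyl)-4-(methoxymethoxy)-2,3-bis(3,4,5-trimethoxyphenoxy)cyclobut-2-en-1-one (racemic) | O=C1C(Oc2cc(OC)c(OC)c(OC)c2)=C(Oc2cc(OC)c(OC)c(OC)c2)C1(OCOC)C(OC)=C
F5 | step 11 | [2,3-dimethoxy-5-(2,4,6-trimethoxyphenoxy)phenyl]boronic acid | COc1cc(OC)c(Oc2cc(OC)c(OC)c(B(O)O)c2)c(OC)c1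
F6 | step 12 | undecaacetate of the target | CC(=O)Oc1cc(OC(C)=O)c(Oc2cc(OC(C)=O)c(OC(C)=O)c(Oc3c(OC(C)=O)cc(OC(C)=O)c(Oc4cc(OC(C)=O)c(OC(C)=O)c(OC(C)=O)c4)c3OC(C)=O)c2)c(OC(C)=O)c1
A1 | alternative 1 | 4,6-difluoro-5-methoxybenzene-1,3-dicarbaldehyde | COc1c(F)c(C=O)cc(C=O)c1F
A2 | alternative 1 | 2,3-dimethoxy-5-(2,4,6-trimethoxyphenoxy)phenol | COc1cc(OC)c(Oc2cc(O)c(OC)c(OC)c2)c(OC)c1
A3 | alternative 1 | 4-[2,3-dimethoxy-5-(2,4,6-trimethoxyphenoxy)phenoxy]-5-methoxy-6-(3,4,5-trimethoxyphenoxy)benzene-1,3-dicarbaldehyde | COc1c(Oc2cc(OC)c(OC)c(OC)c2)c(C=O)cc(C=O)c1Oc1cc(Oc2c(OC)cc(OC)cc2OC)cc(OC)c1OC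
A4 | alternative 2 | methyl 6-[3-[[6-methoxy-2,4,6-trioxo-5-(3,4,5-trimethoxyphenoxy)hexyl]oxy]-4,5-dimethoxyphenoxy]-3,5-dioxohexanoate | COC(=O)CC(=O)CC(=O)COc1cc(OC)c(OC)c(OCC(=O)CC(=O)C(Oc2cc(OC)c(OC)c(OC)c2)C(=O)OC)c1
A5 | alternative 2 | 2-[3-[2,4,6-trihydroxy-3-(3,4,5-trimethoxyphenoxy)phenoxy]-4,5-dimethoxyphenoxy]benzene-1,3,5-triol | Oc1cc(O)c(Oc2cc(OC)c(OC)c(Oc3c(O)cc(O)c(Oc4cc(OC)c(OC)c(OC)c4)c3O)c2)c(O)c1
A6 | alternative 3 | 4-methoxy-3-[2,4,6-trimethoxy-3-(3,4,5-trimethoxyphenoxy)phenoxy]cyclobut-2-en-1-one | O=C1C=C(Oc2c(OC)cc(OC)c(Oc3cc(OC)c(OC)c(OC)c3)c2OC)C1OC
A7 | alternative 3 | 2-(ethynyloxy)-1,3,5-trimethoxybenzene | C#COc1c(OC)cc(OC)cc1OC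
A8 | alternative 3 | 2-methoxy-3-[2,4,6-trimethoxy-3-(3,4,5-trimethoxyphenoxy)phenoxy]-5-(2,4,6-trimethoxyphenoxy)phenol | Oc1cc(Oc2c(OC)cc(OC)cc2OC)cc(Oc2c(OC)cc(OC)c(Oc3cc(OC)c(OC)c(OC)c3)c2OC)c1OC
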